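A one-way reaction cannot do what the green run did: at 2.50 min it stood at 60.9 % links with second end groups still on hand, yet by 8.00 min it had gained just 7.9 percentage points.

| flask | first end groups | second end groups | remark | time |
|---|---|---|---|---|
| teal | 5.4 mM | 20 mM | run made earlier |  |
| green | 16 mM | 20 mM | run made earlier |  |
| maple | 10 mM | 20.0 mM |  | 2.5 min |
| larch | 20 mM | 20.0 mM |  | 8.0 min |

| teal: time / min | teal: links / % | green: time / min | green: links / % |
|---|---|---|---|
| 1.50 | 63.4 | 0.667 | 32.2 |
| 3.00 | 80.8 | 1.33 | 48.8 |
| 5.00 | 90.5 | 2.50 | 60.9 |
| 6.00 | 92.5 | 4.00 | 63.9 |
| 8.00 | 93.7 | 8.00 | 68.8 |

(each reading ± 1 percentage point)

1. the flask that ends with the higher amount of links, in percent of the first end groups charged, or "neither" when 2 percentage points or less lies between them (maple / larch / neither)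
2. final links, as a percentage of the first end groups charged, in maple
3. final links, as a percentage of the first end groups charged, in larch

- for links the idle adduct and crystals are counted in
- as a solid, counted per litre of solution: crystals
- steps under discussion: first end groups + second end groups <-> links + released group; released group -> by-product carried off; crystals <-> links; second end groups + links <-> idle adduct

So keep a ledger of the first end groups. Each one charged is either still there or has become a link. I book each link against one second end group and one released group, which is a simplification, since a link held as idle adduct has taken up a further second end group and released group can be carried off. Green's knee closes those books as a reading, with its scatter: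

links, and as much released group: 9.74 mM
first end groups left: 6.26 mM
unused of the second end groups: 10.3 mM
quotient: 1.48

Call this the stall quotient: links times released group, over first end groups left times second end groups left, at the point where a run stops gaining quickly. Teal's last reading, at 8.00 min, gives 5.04 by the same count, more than green's 1.48, so the runs do not share one value. I carry green's value to the new flasks as a trial figure and no more. This is my own reckoning:

larch: 11.0 mM links, 54.9 %
maple: 7.23 mM links, 72.3 %

Maple has the time and the second end groups of green's knee, so I expect it near that figure. Larch runs longer, and the slow creep seen in green should lift it somewhat.

The forecast says maple, with 66 % (60 % to 72 %) for maple and 62 % (55 % to 74 %) for larch: “Maple is probably higher, but only modestly.” My ledger names the same flask but differs in both figures.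

The flask gives maple, with 69.6 % in maple against 60.9 % in larch.

    first end groups + second end groups ⇌ links + released group (K = 2.40, k = 0.690 L mol⁻¹ s⁻¹)
    released group → by-product carried off (k = 8.50 × 10⁻⁴ s⁻¹)
    crystals ⇌ links, rate k3*(cs3 - [links]) while solid is left; crystals form when [links] > cs3 (solubility = 11.0 mM, k = 0.0950 s⁻¹)
    second end groups + links ⇌ idle adduct, settled at all times (K = 100 L mol⁻¹)

In larch the making of links had 78 % of its turnover behind it at 1.60 min, and the carrying off of released group then ran on, reaching 3.59 mM of by-product at 8.00 min, while crystals stood at 0 % and links ended 6 points above the ledger's stall. On a neighbour of larch with 50 mM of first end groups, the same quotient balances at 15.4 mM links, 30.8 % of its charge, and that flask ends at 33.0 %.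

The runs were generated by integration for an exercise.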